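Octacosanolide is a 29-membered lactone ring whose only functional handle is the ester, so a second handle is built in: the four adjacent methylenes C21–C24 are carried as the ring carbons of a 2,5-disubstituted thiophene. The macrocycle is then cut at C20–C21, between that thiophene and an acyl carbon. The cyclisation precursor is an open-chain ester: 4-(thiophen-2-yl)butyl icosanedioate whose remote carboxyl (C20) is an acid chloride, assembled without statistical esterification from a mono-tert-butyl C20 diacid. One intramolecular Friedel–Crafts acylation at the free thiophene alpha carbon forms C20–C21 and closes the ring; ionic deoxygenation and nickel desulfurisation then erase ketone and sulfur.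

Key step: step 5

Remark: 20-(tert-butoxy)-20-oxoicosanoic acid (3) is assumed to be purchasable as a standard fatty-diacid building block; atom numbers follow the lactone (C1 = carbonyl carbon, C28 = OCH2), and no structural error was found in the target, precursor or cyclisation product.

Step 1
Reactants: 1 4-(thiophen-2-yl)butanoic acid
Product: 2 4-(thiophen-2-yl)butan-1-ol
Conditions: LiAlH4, THF, 0 °C → rt; then H2O, 15% aq. NaOH, H2O
Reagents that add atoms: none
Why: LiAlH4 reduction of a carboxylic acid to the primary alcohol, to which the thiophene ring is inert.

Step 2
Reactants: 2 4-(thiophen-2-yl)butan-1-ol; 3 20-(tert-butoxy)-20-oxoicosanoic acid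
Product: 4 1-tert-butyl 20-[4-(thiophen-2-yl)butyl] icosanedioate
Conditions: N,N'-diisopropylcarbodiimide (DIC), DMAP (cat.), CH2Cl2, 0 °C → rt
Reagents that add atoms: none
Why: Steglich esterification of an unhindered primary alcohol with the single free carboxyl of 3 should give the mixed diester cleanly, so the two ends of the C20 chain are differentiated without a statistical step.

Step 3
Reactants: 4 1-tert-butyl 20-[4-(thiophen-2-yl)butyl] icosanedioate
Product: 5 20-oxo-20-[4-(thiophen-2-yl)butoxy]icosanoic acid
Conditions: TFA/CH2Cl2 (1:3), 1,3-dimethoxybenzene (5 equiv), 0 °C → rt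
Reagents that add atoms: none
Why: Acidolysis of the tert-butyl ester (alkyl–oxygen cleavage, the cation leaving as 2-methylpropene) spares the primary thienylbutyl ester, and the dimethoxybenzene is present to intercept any cation that would otherwise alkylate the free thiophene alpha carbon needed in step 5.

Step 4
Reactants: 5 20-oxo-20-[4-(thiophen-2-yl)butoxy]icosanoic acid
Product: 6 4-(thiophen-2-yl)butyl 20-chloro-20-oxoicosanoate
Conditions: (COCl)2, DMF (cat.), CH2Cl2, 0 °C → rt; concentrated and used crude
Reagents that add atoms: oxalyl chloride, ClC(=O)C(=O)Cl
Why: Chlorination of the acid through the catalytic Vilsmeier-type chloroiminium species gives only gaseous by-products, and without a Lewis acid neither the ester nor the thiophene should react.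

Step 5
Reactants: 6 4-(thiophen-2-yl)butyl 20-chloro-20-oxoicosanoate
Product: 7 2,5-bridged thiophene keto lactone (perimeter O–C1(=O)–(CH2)18–C20(=O)–thiophene C2, thiophene C5–(CH2)4–O; C21–C24 are the thiophene carbons)
Conditions: SnCl4 (10 equiv), CH2Cl2, rt; 6 in CH2Cl2 added by syringe pump over 24 h (final ca. 1 mM); then cold 1 M HCl
Reagents that add atoms: none
Why: SnCl4 activates the acid chloride as an acylium ion (or its tight donor–acceptor complex), whose C20 attacks the only unsubstituted alpha carbon of the 2-alkylthiophene (the future C21) to give a Wheland intermediate that rearomatises by losing HCl, so the bond, once made, does not revert. The closest known reaction type is the high-dilution intramolecular Friedel–Crafts acylation of omega-(2-thienyl)alkanoyl chlorides to 2,5-bridged thienyl ketones; the ester in the chain is only an extra Lewis-basic site, which the excess of SnCl4 covers together with the product ketone. The single new ring is closed by exo attack at the acyl carbon (the C=O stays outside the ring) and is 28-membered through sulfur or 29-membered through C22–C23, the perimeter of the target; with 25 chain atoms between the two alpha carbons the bridge is free of strain. No stereocenter is formed. Two selectivities are needed, alpha over beta substitution and ring closure over chain growth: the first rests on the intrinsic alpha preference of a 2-alkylthiophene in acylation (the 3- and 4-positions gain no geometric advantage in so large a ring), the second on syringe-pump addition into dilute Lewis acid, which keeps the stationary concentration of 6 very low. The ketone that forms deactivates the thiophene, so a second acylation or acid-induced oligomerisation of the product is not expected.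

Step 6
Reactants: 7 2,5-bridged thiophene keto lactone
Product: 9 2,5-bridged thiophene lactone (C20 as CH2), via racemic 20-hydroxy thiophene lactone 8 (not isolated)
Conditions: Et3SiH (4 equiv), TFA/CH2Cl2 (1:1), rt → 40 °C
Reagents that add atoms: none
Why: Ionic hydrogenation: the protonated thienyl ketone takes hydride from the silane to give carbinol 8 (formed racemic, its stereocenter destroyed again), which ionises in TFA to a thienyl-stabilised cation and takes a second hydride, while the lactone is inert and any partial saturation of the thiophene is immaterial because step 7 removes sulfur from thiophene and thiolane alike.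

Step 7
Reactants: 9 2,5-bridged thiophene lactone
Product: 10 octacosanolide
Conditions: Raney Ni (W-2, large excess, washed to neutrality), H2 (1 atm), THF, 60 °C
Reagents that add atoms: none
Why: Raney nickel hydrogenolytic desulfurisation cleaves both C–S bonds and saturates the ring carbons so that C21–C24 emerge as four CH2 groups, and neutral nickel in aprotic THF is chosen so that the lactone is not opened by alkoxide or alcohol.

Compound list
1 | 4-(thiophen-2-yl)butanoic acid | O=C(O)CCCc1cccs1 | starting material
2 | 4-(thiophen-2-yl)butan-1-ol | OCCCCc1cccs1 | intermediate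
3 | 20-(tert-butoxy)-20-oxoicosanoic acid (mono-tert-butyl eicosanedioate) | CC(C)(C)OC(=O)CCCCCCCCCCCCCCCCCCC(=O)O | starting material
4 | 1-tert-butyl 20-[4-(thiophen-2-yl)butyl] icosanedioate | CC(C)(C)OC(=O)CCCCCCCCCCCCCCCCCCC(=O)OCCCCc1cccs1 | intermediate
5 | 20-oxo-20-[4-(thiophen-2-yl)butoxy]icosanoic acid | OC(=O)CCCCCCCCCCCCCCCCCCC(=O)OCCCCc1cccs1 | intermediate
6 | 4-(thiophen-2-yl)butyl 20-chloro-20-oxoicosanoate | O=C(Cl)CCCCCCCCCCCCCCCCCCC(=O)OCCCCc1cccs1 | intermediate
7 | 2,5-bridged thiophene keto lactone (20-oxo; C21–C24 as thiophene) | O=C1CCCCCCCCCCCCCCCCCCC(=O)c2ccc(CCCCO1)s2 | intermediate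
8 | racemic 20-hydroxy thiophene lactone (carbinol at C20, not isolated) | O=C1CCCCCCCCCCCCCCCCCCC(O)c2ccc(CCCCO1)s2 | intermediate
9 | 2,5-bridged thiophene lactone (C20 as CH2; C21–C24 as thiophene) | O=C1CCCCCCCCCCCCCCCCCCCc2ccc(CCCCO1)s2 | intermediate
10 | octacosanolide (oxacyclononacosan-2-one) | O=C1CCCCCCCCCCCCCCCCCCCCCCCCCCCO1 | target

Total step count: 7. Longest linear sequence: 7 steps (1 → 10); acid 3 enters at step 2.

Steps most likely to fail

Step 5 (key step). The risk is that intermolecular acylation (chain growth) keeps pace with ring closure during the slow addition, or that the Lewis acid erodes the ester over the long reaction time. The fallback sets out from 2 and 3 and comes back at 7; it makes the C20–C21 bond intermolecularly and closes the ring at the lactone instead. Alcohol 2 would be silylated (TBSCl, imidazole, DMF) to tert-butyldimethyl[4-(thiophen-2-yl)butoxy]silane F1. Acid 3 would be converted (MeNHOMe·HCl, EDC·HCl, N-methylmorpholine, CH2Cl2) into the Weinreb amide tert-butyl 20-[methoxy(methyl)amino]-20-oxoicosanoate F2. n-BuLi in THF (−78 → 0 °C) should metalate F1 at its free alpha carbon to give {5-[4-(tert-butyldimethylsilyloxy)butyl]thiophen-2-yl}lithium F3. Added to F2 at −78 °C, this should give after NH4Cl work-up tert-butyl 20-{5-[4-(tert-butyldimethylsilyloxy)butyl]thiophen-2-yl}-20-oxoicosanoate F4. TFA/CH2Cl2/H2O then removes silyl ether and tert-butyl ester together; the 2-acyl-5-alkylthiophene has no free alpha carbon and is deactivated, so cation capture is no concern here. This gives the seco acid 20-[5-(4-hydroxybutyl)thiophen-2-yl]-20-oxoicosanoic acid F5. Shiina macrolactonisation (2-methyl-6-nitrobenzoic anhydride, DMAP, CH2Cl2, slow addition, rt) should close the O–C1 bond to give 7.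

Step 6. The risk is that deoxygenation stalls at the carbinol, its ether or an olefin, or that the electron-rich ring suffers acid-mediated side reactions before the second hydride transfer. The fallback sets out from 7 and comes back at 10, removing the ketone oxygen as sulfur. Ethane-1,2-dithiol and BF3·OEt2 in CH2Cl2 should convert the thienyl ketone into the C20 spiro-1,3-dithiolane of the keto lactone F6. Neutral Raney Ni (THF, H2, 60 °C) should then remove the dithiolane (Mozingo reduction) and the thiophene sulfur in one operation, giving 10 directly.

Step 7. The risk is incomplete hydrogenolysis (thiolane or olefin residues), opening of the lactone on residual alkaline nickel, and loss of material by adsorption. The fallback sets out from 9 and comes back at 10; sulfur is removed on the open chain and the ring is re-formed afterwards. Saponification (KOH, EtOH/H2O, reflux, then acidification) should give 20-[5-(4-hydroxybutyl)thiophen-2-yl]icosanoic acid F7. Desulfurisation of its sodium salt (Raney Ni, aq. Na2CO3/EtOH, reflux), where solvolysis no longer matters and forcing conditions are acceptable, should give 28-hydroxyoctacosanoic acid F8. Shiina macrolactonisation under slow addition (2-methyl-6-nitrobenzoic anhydride, DMAP, toluene, 60 °C) should then give 10.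

Further compounds
F1 | step 5 | tert-butyldimethyl[4-(thiophen-2-yl)butoxy]silane | CC(C)(C)[Si](C)(C)OCCCCc1cccs1
F2 | step 5 | tert-butyl 20-[methoxy(methyl)amino]-20-oxoicosanoate | CON(C)C(=O)CCCCCCCCCCCCCCCCCCC(=O)OC(C)(C)C
F3 | step 5 | {5-[4-(tert-butyldimethylsilyloxy)butyl]thiophen-2-yl}lithium | [Li]c1ccc(CCCCO[Si](C)(C)C(C)(C)C)s1
F4 | step 5 | tert-butyl 20-{5-[4-(tert-butyldimethylsilyloxy)butyl]thiophen-2-yl}-20-oxoicosanoate | CC(C)(C)OC(=O)CCCCCCCCCCCCCCCCCCC(=O)c1ccc(CCCCO[Si](C)(C)C(C)(C)C)s1
F5 | step 5 | 20-[5-(4-hydroxybutyl)thiophen-2-yl]-20-oxoicosanoic acid | OC(=O)CCCCCCCCCCCCCCCCCCC(=O)c1ccc(CCCCO)s1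
F6 | step 6 | C20 spiro-1,3-dithiolane of the 2,5-bridged thiophene keto lactone | O=C1CCCCCCCCCCCCCCCCCCC2(SCCS2)c3ccc(CCCCO1)s3
F7 | step 7 | 20-[5-(4-hydroxybutyl)thiophen-2-yl]icosanoic acid | OC(=O)CCCCCCCCCCCCCCCCCCCc1ccc(CCCCO)s1
F8 | step 7 | 28-hydroxyoctacosanoic acid | OC(=O)CCCCCCCCCCCCCCCCCCCCCCCCCCCO
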